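**Retrosynthetic overview**
1. 40 ⇐ tetraol 39 (acetylation of the three secondary hydroxyls) ⇐ lactone 37 (desilylation; the 11(20)-exo-methylene is moved to C11=C12) ⇐ diol 36 by oxidative lactonisation; the C7–O–C19 γ-lactone is the last ring.
2. Ten-membered ring ⇐ C6–C7 by Nozaki–Hiyama–Kishi closure of the vinyl iodide aldehyde 34.
3. C8–C9 ⇐ aldol of ring-A aldehyde 22 with the enolate of dioxolanone 29 (from dimethyl (S)-malate; C17 by Fráter–Seebach methylation, quaternary C8 by self-regeneration of the stereocentre).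
4. Ring A ⇐ intramolecular Diels–Alder reaction of the buta-2,3-dienoate-tethered (Z)-2-siloxydiene 16 (first ring, formed together with a temporary γ-lactone that is opened in step 10), making C1–C10 and C11–C12; 16 ⇐ propionyl oxazolidinone 7 + aldehyde 6 + vinylmagnesium bromide + but-3-ynoic acid.
5. Enabling feature: the C2 oxygen and C9 sit on the two ends of the C1–C10 bond of ring A (O–C2–C1–C10–C9), so a C2–O–C9(=O) ester is a three-atom tether that closes as a temporary γ-lactone ring (C1, C2, O, C9, C10) fused to ring A (C1, C10–C14); the C14 oxygen maps onto a 2-siloxydiene and the C20 methyl onto the allene terminus.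

Key step: step 8

Remark: briarane numbering (C1–C20) is used for all intermediates; the target SMILES is read as the 1S,2R,7S,8S,9R,10S,14S,17R isomer with a 5Z alkene.

**Route**

Step 1
Reactants: 1 2-(2-bromoethyl)-1,3-dioxolane; 2 propyne
Product: 5 (Z)-2-(4-iodo-3-methylbut-3-en-1-yl)-1,3-dioxolane, via Grignard reagent 3 (not isolated), via alkenylcopper reagent 4 (not isolated)
Conditions: Mg, THF, 25 °C; CuBr·SMe2, Et2O/Me2S, −45 °C; propyne, −25 °C; I2, −50 → 0 °C
Reagents that add atoms: iodine, II
Why: syn-carbocupration of propyne (carbometalation) places the alkyl chain and copper cis, and iodinolysis with retention should give the (Z)-trisubstituted vinyl iodide that becomes C5=C6.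

Step 2
Reactants: 5
Product: 6 (Z)-5-iodo-4-methylpent-4-enal
Conditions: 2 M HCl, THF, 25 °C
Reagents that add atoms: water, O
Why: acid-catalysed acetal hydrolysis should free the aldehyde (C2) while the vinyl iodide is inert.

Step 3
Reactants: 7 (S)-4-benzyl-3-propionyloxazolidin-2-one; 6
Product: 9 syn-aldol imide, via boron enolate 8 (not isolated)
Conditions: n-Bu2BOTf, Et3N, CH2Cl2, −78 → 0 °C; then 6, −78 → 0 °C; H2O2, pH 7 buffer, MeOH
Reagents that add atoms: none
Why: Evans syn-aldol reaction through the (Z)-boron enolate and a Zimmerman–Traxler chair, in which the auxiliary should set the carbinol carbon C2 as R (the adjacent C1 centre is erased later).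

Step 4
Reactants: 9
Product: 10 β-hydroxy Weinreb amide
Conditions: MeONHMe·HCl, AlMe3, CH2Cl2, 0 °C
Reagents that add atoms: N,O-dimethylhydroxylamine hydrochloride, CNOC.Cl
Why: aluminium amide transamidation of the β-hydroxy imide (Weinreb amide formation) should release the auxiliary without touching C2.

Step 5
Reactants: 10; 11 vinylmagnesium bromide
Product: 12 (4S,5R,8Z)-5-hydroxy-9-iodo-4,8-dimethylnona-1,8-dien-3-one
Conditions: THF, −78 → 0 °C; inverse quench into cold aqueous NH4Cl
Reagents that add atoms: none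
Why: Grignard addition to a Weinreb amide stops at the chelated tetrahedral intermediate and should give the vinyl ketone that carries C12–C14.

Step 6
Reactants: 12; 13 but-3-ynoic acid
Product: 15 buta-2,3-dienoate of 12, via but-3-ynoate ester 14 (not isolated)
Conditions: DCC, DMAP (cat.), CH2Cl2, 0 °C
Reagents that add atoms: none
Why: carbodiimide (Steglich) esterification of the C2 hydroxyl, during which the but-3-ynoate should isomerise under DMAP to the conjugated allenoate that holds C9, C10, C11 and C20.

Step 7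
Reactants: 15
Product: 16 (3Z)-TBS dienol ether of 15
Conditions: TBSOTf, Et3N, CH2Cl2, −78 → −20 °C
Reagents that add atoms: tert-butyldimethylsilyl trifluoromethanesulfonate, CC(C)(C)[Si](C)(C)OS(=O)(=O)C(F)(F)F
Why: soft enolisation (silyl triflate and amine) at C1, the only enolisable α-position, should give the 2-siloxydiene with C2 cis to the siloxy oxygen because the branched C2 avoids A(1,3) strain with the vinyl group.

Step 8
Reactants: 16
Product: 18 trans-fused keto γ-lactone, via cycloadduct silyl enol ether 17 (not isolated)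
Conditions: toluene (5 mM), BHT, 110 °C; then HF·pyridine, THF, 0 °C
Reagents that add atoms: none
Why: Thermal intramolecular Diels–Alder reaction (concerted, asynchronous [4+2]) of the 2-siloxydiene C12=C13–C14(OTBS)=C1 with the conjugated C10=C11 π-bond of the allenoate, the bond that carries the LUMO; the closest known reaction types are the ester-tethered Diels–Alder reactions of penta-2,4-dienyl acrylates and of dienyl allenecarboxylates, which give γ-lactones with an exocyclic methylene. Ring A (C1, C10, C11, C12, C13, C14) closes by the [4+2] union itself, and the temporary γ-lactone (C1, C2, O, C9, C10) closes in the fused mode because the three-atom tether C2–O–C9 cannot span the bridged alternative. The quaternary centre C1 is controlled by C2: A(1,3) strain with the cis siloxy group on C14 holds C2–H in the diene plane, so the ester oxygen and the dienophile lie on one face and the C3 chain on the other, which puts C15 and C3 cis on the lactone. C10 is controlled by the exo orientation of the tether carbonyl (trans ring fusion, 10-H anti to C15), since the endo-tether geometry would press the ester against the C14 siloxy group, the known steric directing effect of an internal diene substituent next to the tether. The step needs site selectivity for the conjugated over the distal allene π-bond, fused regiochemistry and trans selectivity, and conjugation, tether length and the C14 substituent should secure them in that order. Fluoride then unmasks the C14 ketone without opening the lactone.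

Step 9
Reactants: 18
Product: 19 14α-hydroxy lactone
Conditions: LiBH(s-Bu)3, THF, −78 °C
Reagents that add atoms: none
Why: the bulky trialkylborohydride should attack the C14 ketone along the equatorial trajectory and give the axial 14α-alcohol (trans to C15), faster than it reduces the lactone.

Step 10
Reactants: 19
Product: 20 dihydroxy Weinreb amide
Conditions: MeONHMe·HCl, AlMe3, CH2Cl2, 0 → 25 °C
Reagents that add atoms: N,O-dimethylhydroxylamine hydrochloride, CNOC.Cl
Why: aluminium amide aminolysis of the strained trans-fused γ-lactone (Weinreb amide formation) should cleave the temporary C9–O bond and free the C2 hydroxyl.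

Step 11
Reactants: 20
Product: 21 bis-TBS ether
Conditions: TBSOTf, 2,6-lutidine, CH2Cl2, 0 → 25 °C
Reagents that add atoms: tert-butyldimethylsilyl trifluoromethanesulfonate, CC(C)(C)[Si](C)(C)OS(=O)(=O)C(F)(F)F
Why: silyl triflate silylation should protect the hindered C2 and C14 hydroxyls in one operation.

Step 12
Reactants: 21
Product: 22 C9 aldehyde
Conditions: i-Bu2AlH, THF, −78 °C; Rochelle salt
Reagents that add atoms: none
Why: hydride reduction of the Weinreb amide stops at the chelated hemiaminal and should give the aldehyde with C10 unchanged at low temperature.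

Step 13
Reactants: 23 dimethyl (S)-malate
Product: 25 dimethyl (2S,3R)-3-methylmalate, via dilithium alkoxide enolate 24 (not isolated)
Conditions: LiN(i-Pr)2 (2.2 equiv), THF, −78 → −20 °C; MeI, −78 → 0 °C
Reagents that add atoms: iodomethane, CI
Why: Fráter–Seebach alkylation, in which the chelated dianion should be methylated anti to the alkoxide and so set C17.

Step 14
Reactants: 25
Product: 26 (2S,3R)-3-methylmalic acid
Conditions: KOH, MeOH/H2O, 0 → 25 °C; then HCl
Reagents that add atoms: potassium hydroxide, [K+].[OH-]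
Why: ester saponification should give the diacid without epimerisation at the non-activated centres.

Step 15
Reactants: 26
Product: 27 cis-dioxolanone acid
Conditions: t-BuCHO, TsOH (cat.), H2SO4 (cat.), pentane, reflux, water separator
Reagents that add atoms: pivalaldehyde, CC(C)(C)C=O
Why: acid-catalysed acetalisation of the α-hydroxy acid unit should give the thermodynamic cis-2-tert-butyl-1,3-dioxolan-4-one, whose acetal centre stores the C8 configuration.

Step 16
Reactants: 27
Product: 28 dioxolanone alcohol
Conditions: BH3·THF, THF, 0 → 25 °C; MeOH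
Reagents that add atoms: none
Why: borane reduces the free carboxylic acid (C19) chemoselectively in the presence of the lactone-type dioxolanone.

Step 17
Reactants: 28
Product: 29 dioxolanone TBS ether
Conditions: TBSCl, imidazole, CH2Cl2, 0 °C (crude 28 used at once)
Reagents that add atoms: tert-butylchlorodimethylsilane, CC(C)(C)[Si](C)(C)Cl
Why: fast silylation of the primary alcohol should forestall translactonisation onto the dioxolanone carbonyl.

Step 18
Reactants: 29; 22
Product: 31 aldol adduct, via lithium enolate 30 (not isolated)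
Conditions: LiN(SiMe3)2, THF, −78 °C; then 22, −78 °C; AcOH quench at −78 °C
Reagents that add atoms: none
Why: aldol addition with self-regeneration of the stereocentre, in which attack trans to the tert-butyl group should set quaternary C8, and the Zimmerman–Traxler chair of the cyclic enolate (ring oxygen anti to the new hydroxyl) and Felkin–Anh addition to the α-branched aldehyde both lead to 9R, a matched case.

Step 19
Reactants: 31
Product: 32 C9 TBS ether
Conditions: TBSOTf, 2,6-lutidine, CH2Cl2, −20 → 25 °C
Reagents that add atoms: tert-butyldimethylsilyl trifluoromethanesulfonate, CC(C)(C)[Si](C)(C)OS(=O)(=O)C(F)(F)F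
Why: silyl triflate silylation should cap the C9 hydroxyl so that it cannot later lactonise onto C19.

Step 20
Reactants: 32
Product: 33 C7,C8-diol
Conditions: LiBH4, Et2O, MeOH (1 equiv), 0 → 25 °C
Reagents that add atoms: none
Why: borohydride reduction of the dioxolanone carbonyl (C7) releases pivalaldehyde and should leave the primary C7 alcohol and the free tertiary C8 hydroxyl, with silyl ethers and vinyl iodide untouched.

Step 21
Reactants: 33
Product: 34 α-hydroxy aldehyde
Conditions: TEMPO (cat.), PhI(OAc)2, CH2Cl2, 25 °C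
Reagents that add atoms: none
Why: oxoammonium (TEMPO) oxidation is selective for the primary alcohol and should give the C7 aldehyde beside the unreactive tertiary hydroxyl.

Step 22
Reactants: 34
Product: 35 ten-membered allylic alcohol
Conditions: CrCl2 (10 equiv), NiCl2 (2 mol %), DMSO, 25 °C, slow addition to 2 mM
Reagents that add atoms: none
Why: Nozaki–Hiyama–Kishi macrocyclisation, in which the alkenylchromium species adds to the aldehyde with retention of the Z geometry and closes the C6–C7 bond, while Felkin–Anh addition anti to the C8 oxygen with the smaller C17 branch next to the incoming carbon should give 7S.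

Step 23
Reactants: 35
Product: 36 C7,C8,C19-triol
Conditions: HF·pyridine, pyridine, THF, 0 °C
Reagents that add atoms: none
Why: buffered fluoride desilylation should remove the primary C19 silyl ether much faster than the three hindered secondary ones.

Step 24
Reactants: 36
Product: 37 γ-lactone with 11(20)-exo-methylene
Conditions: TEMPO (cat.), PhI(OAc)2 (2.5 equiv), CH2Cl2, 25 °C
Reagents that add atoms: none
Why: oxidative lactonisation of the 1,4-diol, in which the C19 aldehyde is trapped by the C7 hydroxyl as a lactol and oxidised on, should give the 7,19-lactone only, because C9–O is silylated and the C8 hydroxyl would need a four-membered ring.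

Step 25
Reactants: 37
Product: 38 Δ11-lactone
Conditions: [Co(salen)Cl] (5 mol %; salen = N,N′-bis(3,5-di-tert-butylsalicylidene)-1,2-cyclohexanediaminate), PhSiH3 (10 mol %), benzene, 25 °C
Reagents that add atoms: none
Why: cobalt hydride hydrogen-atom-transfer isomerisation of the 1,1-disubstituted alkene should give the trisubstituted C11=C12 alkene, since hydrogen is returned from the accessible C12 methylene and not from the buried C10–H, and the Δ10 isomer is also disfavoured by allylic strain.

Step 26
Reactants: 38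
Product: 39 tetraol
Conditions: HF·pyridine (excess), THF, 0 → 40 °C
Reagents that add atoms: none
Why: fluoride-mediated global desilylation should free the C2, C9 and C14 hydroxyls under acidic conditions that do not open the lactone.

Step 27
Reactants: 39
Product: 40 target
Conditions: Ac2O, pyridine, DMAP (cat.), CH2Cl2, 0 → 25 °C
Reagents that add atoms: acetic anhydride, CC(=O)OC(C)=O
Why: acylation should esterify the three secondary hydroxyls, while the tertiary C8 hydroxyl between two fully substituted neighbours stays free.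

**Compound list**
1 | 2-(2-bromoethyl)-1,3-dioxolane | BrCCC1OCCO1 | starting material
2 | propyne | CC#C | starting material
3 | 2-(1,3-dioxolan-2-yl)ethylmagnesium bromide | Br[Mg]CCC1OCCO1 | intermediate
4 | (Z)-[4-(1,3-dioxolan-2-yl)-2-methylbut-1-enyl]copper | [Cu]/C=C(/C)CCC1OCCO1 | intermediate
5 | (Z)-2-(4-iodo-3-methylbut-3-en-1-yl)-1,3-dioxolane | I/C=C(/C)CCC1OCCO1 | intermediate
6 | (Z)-5-iodo-4-methylpent-4-enal | I/C=C(/C)CCC=O | intermediate
7 | (S)-4-benzyl-3-propionyloxazolidin-2-one | CCC(=O)N1[C@@H](Cc2ccccc2)COC1=O | starting material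
8 | (Z)-dibutylboron enolate of 7 | C/C=C(\OB(CCCC)CCCC)N1[C@@H](Cc2ccccc2)COC1=O | intermediate
9 | (S)-4-benzyl-3-[(2S,3R,6Z)-3-hydroxy-7-iodo-2,6-dimethylhept-6-enoyl]oxazolidin-2-one | I/C=C(/C)CC[C@@H](O)[C@H](C)C(=O)N1[C@@H](Cc2ccccc2)COC1=O | intermediate
10 | (2S,3R,6Z)-3-hydroxy-7-iodo-N-methoxy-N,2,6-trimethylhept-6-enamide | I/C=C(/C)CC[C@@H](O)[C@H](C)C(=O)N(C)OC | intermediate
11 | vinylmagnesium bromide | C=C[Mg]Br | starting material
12 | (4S,5R,8Z)-5-hydroxy-9-iodo-4,8-dimethylnona-1,8-dien-3-one | I/C=C(/C)CC[C@@H](O)[C@H](C)C(=O)C=C | intermediate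
13 | but-3-ynoic acid | C#CCC(=O)O | starting material
14 | (4S,5R,8Z)-9-iodo-4,8-dimethyl-3-oxonona-1,8-dien-5-yl but-3-ynoate | I/C=C(/C)CC[C@@H](OC(=O)CC#C)[C@H](C)C(=O)C=C | intermediate
15 | (4S,5R,8Z)-9-iodo-4,8-dimethyl-3-oxonona-1,8-dien-5-yl buta-2,3-dienoate | I/C=C(/C)CC[C@@H](OC(=O)C=C=C)[C@H](C)C(=O)C=C | intermediate
16 | (3Z,5R,8Z)-3-(tert-butyldimethylsilyloxy)-9-iodo-4,8-dimethylnona-1,3,8-trien-5-yl buta-2,3-dienoate | I/C=C(/C)CC[C@@H](OC(=O)C=C=C)/C(C)=C(\O[Si](C)(C)C(C)(C)C)C=C | intermediate
17 | Diels–Alder adduct: ring A with C13=C14 TBS enol ether and 11(20)-methylene, trans-fused γ-lactone C9(=O)–O–C2 (15-Me and 10-H trans), (Z)-4-iodo-3-methylbut-3-enyl chain on C2 cis to C15 | I/C=C(/C)CC[C@H]2OC(=O)[C@H]1C(=C)CC=C(O[Si](C)(C)C(C)(C)C)[C@@]12C | intermediate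
18 | keto lactone: as 17 with a C14 ketone | I/C=C(/C)CC[C@H]2OC(=O)[C@H]1C(=C)CCC(=O)[C@@]12C | intermediate
19 | 14α-hydroxy lactone (axial hydroxyl trans to C15) | I/C=C(/C)CC[C@H]2OC(=O)[C@H]1C(=C)CC[C@H](O)[C@@]12C | intermediate
20 | ring-A Weinreb amide (C9) with free 2- and 14-hydroxyls, centres as in 40 | I/C=C(/C)CC[C@@H](O)[C@@]1(C)[C@@H](O)CCC(=C)[C@@H]1C(=O)N(C)OC | intermediate
21 | 2,14-bis-TBS ether of 20 | I/C=C(/C)CC[C@@H](O[Si](C)(C)C(C)(C)C)[C@@]1(C)[C@@H](O[Si](C)(C)C(C)(C)C)CCC(=C)[C@@H]1C(=O)N(C)OC | intermediate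
22 | ring-A C9 aldehyde (2,14-bis-TBS; 11(20)-methylene; Z-vinyl iodide chain) | I/C=C(/C)CC[C@@H](O[Si](C)(C)C(C)(C)C)[C@@]1(C)[C@@H](O[Si](C)(C)C(C)(C)C)CCC(=C)[C@@H]1C=O | intermediate
23 | dimethyl (S)-malate | COC(=O)[C@@H](O)CC(=O)OC | starting material
24 | dilithium alkoxide enolate of 23 | [Li+].[Li+].COC(=O)[C@@H]([O-])C=C([O-])OC | intermediate
25 | dimethyl (2S,3R)-2-hydroxy-3-methylsuccinate | COC(=O)[C@@H](O)[C@@H](C)C(=O)OC | intermediate
26 | (2S,3R)-2-hydroxy-3-methylsuccinic acid | OC(=O)[C@@H](O)[C@@H](C)C(=O)O | intermediate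
27 | (2R)-2-[(2S,4S)-2-tert-butyl-5-oxo-1,3-dioxolan-4-yl]propanoic acid | CC(C)(C)[C@H]1O[C@@H]([C@@H](C)C(=O)O)C(=O)O1 | intermediate
28 | (2S,5S)-2-tert-butyl-5-[(2S)-1-hydroxypropan-2-yl]-1,3-dioxolan-4-one | CC(C)(C)[C@H]1O[C@@H]([C@@H](C)CO)C(=O)O1 | intermediate
29 | (2S,5S)-2-tert-butyl-5-[(2S)-1-(tert-butyldimethylsilyloxy)propan-2-yl]-1,3-dioxolan-4-one | CC(C)(C)[C@H]1O[C@@H]([C@@H](C)CO[Si](C)(C)C(C)(C)C)C(=O)O1 | intermediate
30 | lithium enolate of 29 | [Li+].CC(C)(C)[C@H]1OC([C@@H](C)CO[Si](C)(C)C(C)(C)C)=C([O-])O1 | intermediate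
31 | aldol adduct: (9R)-alcohol, quaternary C8 inside the dioxolanone (C7 carbonyl; new C8–C9 bond trans to tert-butyl), C17/C19 side chain as in 29 | I/C=C(/C)CC[C@@H](O[Si](C)(C)C(C)(C)C)[C@@]1(C)[C@@H](O[Si](C)(C)C(C)(C)C)CCC(=C)[C@@H]1[C@@H](O)[C@@]2([C@@H](C)CO[Si](C)(C)C(C)(C)C)O[C@H](C(C)(C)C)OC2=O | intermediate
32 | 9-O-TBS ether of 31 | I/C=C(/C)CC[C@@H](O[Si](C)(C)C(C)(C)C)[C@@]1(C)[C@@H](O[Si](C)(C)C(C)(C)C)CCC(=C)[C@@H]1[C@@H](O[Si](C)(C)C(C)(C)C)[C@@]2([C@@H](C)CO[Si](C)(C)C(C)(C)C)O[C@H](C(C)(C)C)OC2=O | intermediate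
33 | C7 primary alcohol, C8 tertiary alcohol (2,9,14,19-tetra-TBS; vinyl iodide chain) | I/C=C(/C)CC[C@@H](O[Si](C)(C)C(C)(C)C)[C@@]1(C)[C@@H](O[Si](C)(C)C(C)(C)C)CCC(=C)[C@@H]1[C@@H](O[Si](C)(C)C(C)(C)C)[C@@](O)(CO)[C@@H](C)CO[Si](C)(C)C(C)(C)C | intermediate
34 | C7 aldehyde with free C8 hydroxyl (seco precursor of the ten-membered ring) | I/C=C(/C)CC[C@@H](O[Si](C)(C)C(C)(C)C)[C@@]1(C)[C@@H](O[Si](C)(C)C(C)(C)C)CCC(=C)[C@@H]1[C@@H](O[Si](C)(C)C(C)(C)C)[C@@](O)(C=O)[C@@H](C)CO[Si](C)(C)C(C)(C)C | intermediate
35 | bicyclo[8.4.0] core: (5Z)-alkene, (7S)-7,8-diol, 2,9,14,19-tetra-TBS, 11(20)-methylene | CC(C)(C)[Si](C)(C)O[C@H]1CCC(=C)[C@@H]2[C@@H](O[Si](C)(C)C(C)(C)C)[C@@]([C@@H](C)CO[Si](C)(C)C(C)(C)C)(O)[C@H](/C=C(/C)CC[C@@H](O[Si](C)(C)C(C)(C)C)[C@@]12C)O | intermediate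
36 | 7,8,19-triol (2,9,14-tri-TBS) | CC(C)(C)[Si](C)(C)O[C@H]1CCC(=C)[C@@H]2[C@@H](O[Si](C)(C)C(C)(C)C)[C@@]([C@@H](C)CO)(O)[C@H](/C=C(/C)CC[C@@H](O[Si](C)(C)C(C)(C)C)[C@@]12C)O | intermediate
37 | 2,9,14-tri-O-TBS 11(20)-exo-methylene 7,19-lactone | CC(C)(C)[Si](C)(C)O[C@H]1CCC(=C)[C@@H]2[C@@H](O[Si](C)(C)C(C)(C)C)[C@@]3(O)[C@H](/C=C(/C)CC[C@@H](O[Si](C)(C)C(C)(C)C)[C@@]12C)OC(=O)[C@@H]3C | intermediate
38 | 2,9,14-tri-O-TBS Δ11-lactone | CC(C)(C)[Si](C)(C)O[C@H]1CC=C(C)[C@@H]2[C@@H](O[Si](C)(C)C(C)(C)C)[C@@]3(O)[C@H](/C=C(/C)CC[C@@H](O[Si](C)(C)C(C)(C)C)[C@@]12C)OC(=O)[C@@H]3C | intermediate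
39 | 2,9,14-tri-O-deacetyl derivative of the target (tetraol) | O[C@H]1CC=C(C)[C@@H]2[C@@H](O)[C@@]3(O)[C@H](/C=C(/C)CC[C@@H](O)[C@@]12C)OC(=O)[C@@H]3C | intermediate
40 | target | CC(=O)O[C@H]1CC=C(C)[C@@H]2[C@@H](OC(C)=O)[C@@]3(O)[C@H](/C=C(/C)CC[C@@H](OC(C)=O)[C@@]12C)OC(=O)[C@@H]3C | target

**Step count**
Total: 27 steps. Longest linear sequence: 22 steps (steps 1–12 and 18–27); the dioxolanone branch (steps 13–17) joins at step 18.

**Steps most likely to fail**

Step 8. The cycloaddition may run through the distal C11=C20 π-bond of the allene (a six-membered lactone with C20 in the new carbocycle), or lose trans selectivity if the dienol ether geometry scrambles on heating. The fallback sets out from 12 and replaces the allene by an alkyne, which offers only one reachable π-bond. Esterification of 12 with but-2-ynoic acid (DCC, DMAP) gives the but-2-ynoate ester F1. Soft enolisation (TBSOTf, Et3N) gives the (Z)-silyl dienol ether F2, and heating in toluene at 130 °C should give the cyclohexa-1,4-diene lactone F3, in which C1 is set by the same A(1,3) control and C10 is still trigonal. Photochemical deconjugation of the α,β-unsaturated lactone (254 nm, 1,2-dimethylimidazole cat., hexane) transfers a hydrogen from the C20 methyl, which is held cis to the carbonyl, and reprotonates the dienol at C10 on the face away from C15. This returns to the route at 17, which is desilylated to 18 as in step 8.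

Step 22. Ring closure may show poor facial selectivity at C7, because chelation of chromium by the free C8 hydroxyl competes with the Felkin–Anh pathway in a strained ten-membered transition state. The fallback sets out from 34 and moves C7 control from the substrate to a reagent. The mixture of 35 and its C7 epimer F5 obtained from the cyclisation is oxidised with MnO2 to the (Z)-enone F6. Corey–Bakshi–Shibata reduction ((R)-2-methyl-oxazaborolidine, BH3·SMe2, with the quaternary C8 as the large group) should return to the route at 35.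

Step 18. The basic lithium enolate may deprotonate the hindered, β,γ-unsaturated aldehyde 22 at C10 instead of adding to it, or the crowded aldolate may revert. The fallback sets out from 29 and avoids a basic enolate in the bond-forming event. Treatment of 29 with LiN(SiMe3)2 and Me3SiCl gives the silyl ketene acetal F4. Mukaiyama aldol addition of F4 to 22 (BF3·OEt2, CH2Cl2, −78 °C) proceeds through an open transition state, anti to the tert-butyl group and Felkin–Anh on the aldehyde, and should return to the route at 31.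

**Further compounds**
F1 | step 8 | (4S,5R,8Z)-9-iodo-4,8-dimethyl-3-oxonona-1,8-dien-5-yl but-2-ynoate | I/C=C(/C)CC[C@@H](OC(=O)C#CC)[C@H](C)C(=O)C=C
F2 | step 8 | (3Z,5R,8Z)-3-(tert-butyldimethylsilyloxy)-9-iodo-4,8-dimethylnona-1,3,8-trien-5-yl but-2-ynoate | I/C=C(/C)CC[C@@H](OC(=O)C#CC)/C(C)=C(\O[Si](C)(C)C(C)(C)C)C=C
F3 | step 8 | cyclohexa-1,4-diene lactone (C10=C11 conjugated with the C9 lactone carbonyl, C13=C14 TBS enol ether) | I/C=C(/C)CC[C@H]2OC(=O)C1=C(C)CC=C(O[Si](C)(C)C(C)(C)C)[C@@]12C
F4 | step 18 | trimethylsilyl ketene acetal of 29 | CC(C)(C)[C@H]1OC([C@@H](C)CO[Si](C)(C)C(C)(C)C)=C(O[Si](C)(C)C)O1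
F5 | step 22 | C7 epimer of 35 | CC(C)(C)[Si](C)(C)O[C@H]1CCC(=C)[C@@H]2[C@@H](O[Si](C)(C)C(C)(C)C)[C@@]([C@@H](C)CO[Si](C)(C)C(C)(C)C)(O)[C@@H](/C=C(/C)CC[C@@H](O[Si](C)(C)C(C)(C)C)[C@@]12C)O
F6 | step 22 | (5Z)-7-ketone (enone) derived from 35 and F5 | CC(C)(C)[Si](C)(C)O[C@H]1CCC(=C)[C@@H]2[C@@H](O[Si](C)(C)C(C)(C)C)[C@@]([C@@H](C)CO[Si](C)(C)C(C)(C)C)(O)C(=O)/C=C(/C)CC[C@@H](O[Si](C)(C)C(C)(C)C)[C@@]12C
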